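The cyclohexene ring (carotenoid numbering: ring C1–C6, alkyne C7≡C8) is cut into two three-carbon units. C4–C5(Me)=C6 is a 2-methylallyl unit that already carries the alkyne; C1(Me)2–C2–C3(OH) is a masked 3-methylbut-3-enal. One flask operation joins them: a chiral-phosphoric-acid-catalysed allylboration forms C3–C4 and sets the C3 carbinol, then triflic acid closes C1–C6 by cation–olefin cyclisation. The step exploits the homoallylic relation of the C3 hydroxyl to the C5=C6 bond and the gem-dimethyl carbon C1 as a tertiary cation. Its precursors are an acyclic, racemic α-alkynyl allylboronate and a β,γ-unsaturated aldehyde. Three Wittig olefinations then extend the C15 block to the C30 aldehyde.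

Key step: step 4

Assumption: (R)-TRIP, (R)-3,3'-bis(2,4,6-triisopropylphenyl)-1,1'-binaphthyl-2,2'-diyl hydrogen phosphate, is taken to direct allyl transfer to the Re face of aldehyde 8, as with simple aldehydes; if the sense proves opposite, (S)-TRIP is used with no other change.

Step 1
Reactants: 1 (E)-3-methylpent-2-en-4-yn-1-ol
Product: 2 (E)-3-methylpent-2-en-4-yn-1-yl pivalate
Conditions: pivaloyl chloride, NEt3, DMAP (cat.), CH2Cl2, 0 °C to rt
Reagents that add atoms: pivaloyl chloride, CC(C)(C)C(=O)Cl
Why: Acylation of the primary allylic alcohol gives an ester that should tolerate the alkynyllithium of step 2 and, once protonated on its carbonyl oxygen, resist ionisation in the acid stage of step 4.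

Step 2
Reactants: 3 isopropenylboronic acid pinacol ester; 2 (E)-3-methylpent-2-en-4-yn-1-yl pivalate
Product: 6 (E)-3,7-dimethyl-6-(4,4,5,5-tetramethyl-1,3,2-dioxaborolan-2-yl)octa-2,7-dien-4-yn-1-yl pivalate (racemic), via α-chloroallylboronate 4 (not isolated), via lithium acetylide 5 (not isolated)
Conditions: CH2Cl2, n-BuLi, THF, −100 °C, then 3, −100 °C to rt; separately 2, n-BuLi, THF, −78 °C; the two solutions combined at −78 °C, then rt
Reagents that add atoms: dichloromethane, ClCCl
Why: Matteson homologation of the alkenylboronate (1,2-metallate shift in the dichloromethyl ate complex), then displacement of the α-chloride through an alkynyl ate complex and a second 1,2-shift, should place boron, isopropenyl and alkynyl groups on the future C6; no stereocontrol is needed because this carbon becomes sp2 in step 4.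

Step 3
Reactants: 7 3-methylbut-3-en-1-ol
Product: 8 3-methylbut-3-enal
Conditions: Dess–Martin periodinane, NaHCO3, CH2Cl2, 0 °C; the solution is used at once
Reagents that add atoms: none
Why: Dess–Martin oxidation under buffered, non-acidic conditions should give the β,γ-unsaturated aldehyde without migration of the double bond into conjugation.

Step 4
Reactants: 6 racemic α-alkynyl allylboronate (1.5 equiv); 8 3-methylbut-3-enal
Product: 10 (E)-5-[(4R)-4-hydroxy-2,6,6-trimethylcyclohex-1-en-1-yl]-3-methylpent-2-en-4-yn-1-yl pivalate, via homoallylic borate 9 (not isolated)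
Conditions: (R)-TRIP (5 mol%), toluene, −40 °C; then CH2Cl2, TfOH (4 equiv), −78 to −30 °C; aq. NaHCO3
Reagents that add atoms: none
Why: Stage one is a chiral-phosphoric-acid-catalysed allylboration: the phosphate activates the pinacol boronate, aldehyde 8 reacts through a closed chair (Zimmerman–Traxler) transition state at the unsubstituted allyl terminus C4, boron moves to oxygen and the double bond shifts to C5=C6, so C3–C4 forms with the alkyne already on C6. The C3 carbinol, the only stereocentre, is set here by the catalyst, (R)-TRIP being expected to deliver the allyl unit to the Re face of 8, which corresponds to the (3R) ring; the racemic boron-bearing carbon of 6 and the E/Z geometry of the new C5=C6 bond are both erased in stage two, so only this facial selectivity matters. Stage two is a cation–olefin cyclisation of the pseudoionone-to-ionone type: TfOH protonates the isopropenyl group to the tertiary C1 cation, which is attacked by C6 of the trisubstituted enyne alkene in a 6-endo-trig closure that forms C1–C6 and the gem-dimethyl carbon and leaves a tertiary cation at C5. Loss of the C6 proton gives the tetrasubstituted C5=C6 bond conjugated with the alkyne, the thermodynamic position under reversible protonation. The selectivities needed are allyl rather than propargyl/allenyl transfer from 6 (six-membered allyl transition state, internal alkyne), initiation at the more basic isopropenyl group rather than at the alkynyl-deactivated C5=C6 bond, and 6-endo rather than 5-exo closure (5-exo would join two fully substituted carbons and give a secondary cation). The borate on O3 and the O-protonated pivalate should keep both oxygen functions out of the cationic chemistry.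

Step 5
Reactants: 10 ring pivalate
Product: 11 (R)-4-[(E)-5-hydroxy-3-methylpent-3-en-1-yn-1-yl]-3,5,5-trimethylcyclohex-3-en-1-ol
Conditions: i-Bu2AlH (3 equiv), CH2Cl2, −78 °C; aq. KNaC4H4O6
Reagents that add atoms: none
Why: Hydride cleavage of the pivalate should leave the enyne, the ring alkene and the stereocentre untouched.

Step 6
Reactants: 11 C15 diol
Product: 12 {(E)-5-[(4R)-4-hydroxy-2,6,6-trimethylcyclohex-1-en-1-yl]-3-methylpent-2-en-4-yn-1-yl}triphenylphosphonium bromide
Conditions: PPh3·HBr, MeOH, rt; crystallisation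
Reagents that add atoms: triphenylphosphine hydrobromide, [Br-].c1ccc([PH+](c2ccccc2)c2ccccc2)cc1
Why: Acid-mediated substitution of the primary allylic hydroxyl by triphenylphosphine is the usual entry to C15 carotenoid Wittig salts; the secondary homoallylic C3 hydroxyl should not ionise, and any 9Z salt formed through the allylic cation should be removed by crystallisation.

Step 7
Reactants: 13 (2E,4E,6E)-2,7-dimethylocta-2,4,6-trienedial (3 equiv); 14 (1,3-dioxolan-2-ylmethyl)triphenylphosphonium bromide
Product: 16 (2E,4E,6E,8E)-9-(1,3-dioxolan-2-yl)-2,7-dimethylnona-2,4,6,8-tetraenal, via dioxolanylmethylene phosphorane 15 (not isolated)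
Conditions: 14, t-BuOK, THF, 0 °C; added to 13, THF, −20 °C to rt; then I2 (cat.), CH2Cl2, daylight
Reagents that add atoms: none
Why: Wittig mono-olefination of the symmetrical dialdehyde, used in excess so that one formyl group stays free, should add the masked C11'–C10' unit, and iodine-catalysed equilibration should give the E bond.

Step 8
Reactants: 12 C15 phosphonium bromide; 16 C12 aldehyde acetal
Product: 19 (3R)-3-hydroxy-7,8-didehydro-10'-apo-β-caroten-10'-al, via allylic ylide 17 (not isolated), via C27 dioxolane 18 (not isolated)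
Conditions: NaOMe, MeOH/CH2Cl2, 0 °C to rt; then 1 M HCl, THF, rt; then heptane, 80 °C
Reagents that add atoms: water, O
Why: Wittig olefination with the semi-stabilised allylic ylide (free hydroxyl tolerated) should form C11=C12, dilute acid should unmask the conjugated aldehyde, and gentle heating should convert the hindered 11Z fraction into the E isomer without iodine, which would equilibrate the 9-position next to the alkyne.

Step 9
Reactants: 19 C27 aldehyde; 20 2-(triphenylphosphoranylidene)propanal
Product: 21 (3R)-3-hydroxy-7,8-didehydro-8'-apo-β-caroten-8'-al (target)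
Conditions: 20 (1.5 equiv), toluene, 80 °C, argon, dark
Reagents that add atoms: none
Why: Wittig olefination with the formyl-stabilised ylide should be E-selective and add C9' with its methyl group and the C8' aldehyde; the α-branched, more conjugated product aldehyde should react much more slowly than 19, which limits over-homologation.

Compound list
1 | (E)-3-methylpent-2-en-4-yn-1-ol | C#C/C(C)=C/CO | starting material
2 | (E)-3-methylpent-2-en-4-yn-1-yl pivalate | C#C/C(C)=C/COC(=O)C(C)(C)C | intermediate
3 | isopropenylboronic acid pinacol ester | CC(=C)B1OC(C)(C)C(C)(C)O1 | starting material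
4 | 2-(1-chloro-2-methylprop-2-en-1-yl)-4,4,5,5-tetramethyl-1,3,2-dioxaborolane (racemic) | CC(=C)C(Cl)B1OC(C)(C)C(C)(C)O1 | intermediate (not isolated)
5 | lithium acetylide of 2 | [Li]C#C/C(C)=C/COC(=O)C(C)(C)C | intermediate (not isolated)
6 | (E)-3,7-dimethyl-6-(4,4,5,5-tetramethyl-1,3,2-dioxaborolan-2-yl)octa-2,7-dien-4-yn-1-yl pivalate (racemic) | CC(=C)C(C#C/C(C)=C/COC(=O)C(C)(C)C)B1OC(C)(C)C(C)(C)O1 | intermediate
7 | 3-methylbut-3-en-1-ol | CC(=C)CCO | starting material
8 | 3-methylbut-3-enal | CC(=C)CC=O | intermediate
9 | (2E,9S)-3,7,11-trimethyl-9-[(4,4,5,5-tetramethyl-1,3,2-dioxaborolan-2-yl)oxy]dodeca-2,6,11-trien-4-yn-1-yl pivalate (6E/6Z mixture; same spatial arrangement at the carbinol as the (3R) ring) | C=C(C)C[C@H](OB1OC(C)(C)C(C)(C)O1)CC(C)=CC#C/C(C)=C/COC(=O)C(C)(C)C | intermediate (not isolated)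
10 | (E)-5-[(4R)-4-hydroxy-2,6,6-trimethylcyclohex-1-en-1-yl]-3-methylpent-2-en-4-yn-1-yl pivalate | CC1=C(C#C/C(C)=C/COC(=O)C(C)(C)C)C(C)(C)C[C@H](O)C1 | intermediate
11 | (R)-4-[(E)-5-hydroxy-3-methylpent-3-en-1-yn-1-yl]-3,5,5-trimethylcyclohex-3-en-1-ol | CC1=C(C#C/C(C)=C/CO)C(C)(C)C[C@H](O)C1 | intermediate
12 | {(E)-5-[(4R)-4-hydroxy-2,6,6-trimethylcyclohex-1-en-1-yl]-3-methylpent-2-en-4-yn-1-yl}triphenylphosphonium bromide | CC1=C(C#C/C(C)=C/C[P+](c2ccccc2)(c2ccccc2)c2ccccc2)C(C)(C)C[C@H](O)C1.[Br-] | intermediate
13 | (2E,4E,6E)-2,7-dimethylocta-2,4,6-trienedial | O=C/C(C)=C/C=C/C=C(\C)C=O | starting material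
14 | (1,3-dioxolan-2-ylmethyl)triphenylphosphonium bromide | [Br-].C1COC(C[P+](c2ccccc2)(c2ccccc2)c2ccccc2)O1 | starting material
15 | (1,3-dioxolan-2-ylmethylene)triphenylphosphorane | C1COC(C=P(c2ccccc2)(c2ccccc2)c2ccccc2)O1 | intermediate (not isolated)
16 | (2E,4E,6E,8E)-9-(1,3-dioxolan-2-yl)-2,7-dimethylnona-2,4,6,8-tetraenal | O=C/C(C)=C/C=C/C=C(C)/C=C/C1OCCO1 | intermediate
17 | ylide of 12 | CC1=C(C#C/C(C)=C/C=P(c2ccccc2)(c2ccccc2)c2ccccc2)C(C)(C)C[C@H](O)C1 | intermediate (not isolated)
18 | (3R)-3-hydroxy-7,8-didehydro-10'-apo-β-caroten-10'-al ethylene acetal (11E/11Z mixture) | CC1=C(C#C/C(C)=C/C=CC(/C)=C/C=C/C=C(C)/C=C/C2OCCO2)C(C)(C)C[C@H](O)C1 | intermediate (not isolated)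
19 | (3R)-3-hydroxy-7,8-didehydro-10'-apo-β-caroten-10'-al | CC1=C(C#C/C(C)=C/C=C/C(C)=C/C=C/C=C(C)/C=C/C=O)C(C)(C)C[C@H](O)C1 | intermediate
20 | 2-(triphenylphosphoranylidene)propanal | CC(C=O)=P(c1ccccc1)(c1ccccc1)c1ccccc1 | starting material
21 | (3R)-3-hydroxy-7,8-didehydro-8'-apo-β-caroten-8'-al | CC1=C(C#C/C(C)=C/C=C/C(C)=C/C=C/C=C(C)/C=C/C=C(\C)C=O)C(C)(C)C[C@H](O)C1 | target

Total step count: 9. Longest linear sequence: 7 steps (1, 2, 4, 5, 6, 8, 9).

Steps most likely to fail

Step 4. The catalyst may not differentiate the two faces of the α-unbranched aldehyde well enough. In the acid stage the protonated allylic ester may ionise, or the C1 cation may eliminate or be trapped before it closes, leaving acyclic dienes or the wrong alkene position. The fallback takes the ring from the chiral pool instead of building it. Setting out from 2, commercial (4R,6R)-4-hydroxy-2,2,6-trimethylcyclohexanone F1 is silylated (TBSCl, imidazole, DMF) to the silyl ether F2. This is converted (LiN(i-Pr)2, PhNTf2, THF, −78 °C) into the enol triflate F3, which is coupled with alkyne 2 (Pd(PPh3)4, CuI, i-Pr2NH) to the silylated enyne F4. Desilylation (Bu4NF, THF) comes back to the route at 10.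

Step 2. The alkynyl group may migrate too slowly in the ate complex, so that the complex reverts or the allylic chloride is scrambled by chloride. The fallback makes the carbon–boron bond by allylic substitution instead. Setting out from 2, Sonogashira coupling (Pd(PPh3)4, CuI, NEt3) with (E)-3-iodo-2-methylprop-2-en-1-ol F5 gives the dienynol F6. ClCO2Me and pyridine give the methyl carbonate F7. Copper-catalysed borylation with allylic transposition (B2pin2, CuCl, Xantphos, t-BuOK, THF) puts boron on the carbon next to the alkyne and comes back at 6.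

Step 9. The vinylogous aldehyde 19 may react sluggishly with the stabilised ylide, and the product aldehyde may be olefinated a second time. The fallback builds C9' and C8' into the C10 block before the ring is attached. Setting out from 13 and 12, 1,1-dimethoxypropan-2-one F8 and CH2=CHMgBr (THF, 0 °C) give the tertiary allylic alcohol F9. PPh3·HBr in MeOH converts it with allylic transposition into (E)-(4,4-dimethoxy-3-methylbut-2-en-1-yl)triphenylphosphonium bromide F10. Wittig reaction of F10 with excess 13 (NaOMe, MeOH/CH2Cl2) gives the C15 aldehyde acetal F11. Wittig reaction of F11 with 12 (NaOMe) gives the C30 dimethyl acetal F12, and hydrolysis with dilute acid comes back at 21.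

Further compounds
F1 | step 4 | (4R,6R)-4-hydroxy-2,2,6-trimethylcyclohexanone | O=C1C(C)(C)C[C@H](O)C[C@H]1C
F2 | step 4 | (4R,6R)-4-(tert-butyldimethylsilyloxy)-2,2,6-trimethylcyclohexanone | O=C1C(C)(C)C[C@H](O[Si](C)(C)C(C)(C)C)C[C@H]1C
F3 | step 4 | (4R)-4-(tert-butyldimethylsilyloxy)-2,6,6-trimethylcyclohex-1-en-1-yl trifluoromethanesulfonate | CC1=C(OS(=O)(=O)C(F)(F)F)C(C)(C)C[C@H](O[Si](C)(C)C(C)(C)C)C1
F4 | step 4 | (E)-5-[(4R)-4-(tert-butyldimethylsilyloxy)-2,6,6-trimethylcyclohex-1-en-1-yl]-3-methylpent-2-en-4-yn-1-yl pivalate | CC1=C(C#C/C(C)=C/COC(=O)C(C)(C)C)C(C)(C)C[C@H](O[Si](C)(C)C(C)(C)C)C1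
F5 | step 2 | (E)-3-iodo-2-methylprop-2-en-1-ol | OC/C(C)=C/I
F6 | step 2 | (2E,6E)-8-hydroxy-3,7-dimethylocta-2,6-dien-4-yn-1-yl pivalate | OC/C(C)=C/C#C/C(C)=C/COC(=O)C(C)(C)C
F7 | step 2 | (2E,6E)-8-(methoxycarbonyloxy)-3,7-dimethylocta-2,6-dien-4-yn-1-yl pivalate | COC(=O)OC/C(C)=C/C#C/C(C)=C/COC(=O)C(C)(C)C
F8 | step 9 | 1,1-dimethoxypropan-2-one | CC(=O)C(OC)OC
F9 | step 9 | 1,1-dimethoxy-2-methylbut-3-en-2-ol | C=CC(C)(O)C(OC)OC
F10 | step 9 | (E)-(4,4-dimethoxy-3-methylbut-2-en-1-yl)triphenylphosphonium bromide | [Br-].COC(OC)/C(C)=C/C[P+](c1ccccc1)(c1ccccc1)c1ccccc1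
F11 | step 9 | (2E,4E,6E,8E,10E)-12,12-dimethoxy-2,7,11-trimethyldodeca-2,4,6,8,10-pentaenal | O=C/C(C)=C/C=C/C=C(C)/C=C/C=C(\C)C(OC)OC
F12 | step 9 | (3R)-3-hydroxy-7,8-didehydro-8'-apo-β-caroten-8'-al dimethyl acetal | CC1=C(C#C/C(C)=C/C=C/C(C)=C/C=C/C=C(C)/C=C/C=C(\C)C(OC)OC)C(C)(C)C[C@H](O)C1
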